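**Retrosynthetic overview**
1. Target 27 ⇐ macrocyclic acetonide 23 (acetonide removal, 9-O-acetylation, 8-O-angeloylation, desilylation).
2. 23 ⇐ seco acid 22 by cutting C7–C8: the C8 dioxolanyl radical (from decarboxylation) closes the ten-membered ring onto C7 of a 3-(phenylsulfonylmethyl)butenolide; loss of PhSO2• unveils the exocyclic methylene and C7 and C8 are set together.
3. 22 ⇐ vinyl carbinol 16 + acid 18 (esterification, ring-closing metathesis to the butenolide); C6 comes from an enantioselective vinyl addition to enal 15.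
4. 15 ⇐ (Z)-α-iodoenoate 9 + dioxolane acid 13 (nickel/photoredox decarboxylative alkenylation, C9–C10); 13 comes from D-erythronolactone acetonide.
5. 9 ⇐ (S)-5-(hydroxymethyl)butyrolactone (C1–C4, C15) + dimethoxyacetaldehyde (C5, C6). Ring order: dioxolane (chiral pool) → butenolide (metathesis) → ten-membered carbocycle (radical step).

Assumption: locants C1–C15 are the germacrane locants of the target (C6 bears the lactone oxygen, C12 = lactone carbonyl, C13 = exocyclic CH2, C14 = ester carbon, C15 = CH2OH carbon); the SMILES is read as 2S,6R,7S,8S,9S with both ring olefins cis within the ring (E by CIP).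

**Route**

Step 1
Reactants: 1 (S)-5-(hydroxymethyl)dihydrofuran-2(3H)-one
Product: 2 (S)-5-{[(triethylsilyl)oxy]methyl}dihydrofuran-2(3H)-one
Conditions: Et3SiCl, imidazole, CH2Cl2, 0 °C
Reagents that add atoms: chlorotriethylsilane, CC[Si](Cl)(CC)CC
Why: Standard silylation of the primary alcohol; the C2 stereocentre (S) is taken from the chiral pool and is never touched again.

Step 2
Reactants: 2 (S)-5-{[(triethylsilyl)oxy]methyl}dihydrofuran-2(3H)-one; 3 2,2-dimethoxyacetaldehyde
Product: 5 (5S,3E)-3-(2,2-dimethoxyethylidene)-5-{[(triethylsilyl)oxy]methyl}dihydrofuran-2(3H)-one, via phosphono lactone 4 (not isolated)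
Conditions: LiN(iPr)2 (1.1 equiv), THF, −78 °C; ClP(O)(OEt)2; LiN(iPr)2 (2.2 equiv), −78 → 0 °C; then 3, 0 °C → rt
Reagents that add atoms: none
Why: Enolate O-phosphorylation, base-induced 1,3-phosphoryl shift from O to C and Horner–Wadsworth–Emmons olefination with the non-enolisable aldehyde give the E-alkylidene lactone (C6 anti to the carbonyl), which fixes the C4=C5 geometry of the target.

Step 3
Reactants: 5 (5S,3E)-3-(2,2-dimethoxyethylidene)-5-{[(triethylsilyl)oxy]methyl}dihydrofuran-2(3H)-one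
Product: 6 (2E,4S)-2-(2,2-dimethoxyethylidene)-5-[(triethylsilyl)oxy]pentane-1,4-diol
Conditions: iBu2AlH (4 equiv), CH2Cl2, −78 → 0 °C; aq. potassium sodium tartrate
Reagents that add atoms: none
Why: 1,2-Reduction of the conjugated lactone by the aluminium hydride opens it to the C15 allylic alcohol and the C2 alcohol without touching the olefin or the acetal.

Step 4
Reactants: 6 (2E,4S)-2-(2,2-dimethoxyethylidene)-5-[(triethylsilyl)oxy]pentane-1,4-diol
Product: 7 (2S,4E)-6,6-dimethoxy-1-[(triethylsilyl)oxy]-2-[(triisopropylsilyl)oxy]-4-{[(triisopropylsilyl)oxy]methyl}hex-4-ene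
Conditions: iPr3SiOTf, 2,6-lutidine, CH2Cl2, 0 °C → rt
Reagents that add atoms: triisopropylsilyl triflate, CC(C)[Si](OS(=O)(=O)C(F)(F)F)(C(C)C)C(C)C
Why: Bis-silylation; the acid-robust TIPS ethers protect O2 and O15 up to the last step.

Step 5
Reactants: 7 (2S,4E)-6,6-dimethoxy-1-[(triethylsilyl)oxy]-2-[(triisopropylsilyl)oxy]-4-{[(triisopropylsilyl)oxy]methyl}hex-4-ene
Product: 9 methyl (2Z,4S,6E)-2-iodo-8,8-dimethoxy-4-[(triisopropylsilyl)oxy]-6-{[(triisopropylsilyl)oxy]methyl}octa-2,6-dienoate, via aldehyde 8 (not isolated)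
Conditions: (COCl)2, DMSO, CH2Cl2, −78 → −30 °C; Et3N, −78 °C; then Ph3P=C(I)CO2Me (made separately from Ph3P=CHCO2Me and N-iodosuccinimide, CH2Cl2, −20 °C), → rt
Reagents that add atoms: methyl (triphenylphosphoranylidene)acetate, COC(=O)C=P(c1ccccc1)(c1ccccc1)c1ccccc1; N-iodosuccinimide, O=C1CCC(=O)N1I
Why: Swern conditions convert the primary triethylsilyl ether directly into the aldehyde, and the in situ Wittig reaction with the stabilised iodo ylide gives the Z-α-iodoenoate (C2 anti to the ester), the geometry needed for C1=C10.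

Step 6
Reactants: 10 2,3-O-isopropylidene-D-erythronolactone
Product: 12 methyl (4R,5R)-5-(hydroxymethyl)-2,2-dimethyl-1,3-dioxolane-4-carboxylate, via potassium carboxylate 11 (not isolated)
Conditions: KOH, MeOH/H2O, rt; evaporate; MeI, DMF, 0 °C (used at once to avoid relactonisation)
Reagents that add atoms: potassium hydroxide, [K+].[OH-]; iodomethane, CI
Why: Saponification and O-alkylation of the carboxylate open the lactone with its two ends differentiated; neither stereocentre is touched.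

Step 7
Reactants: 12 methyl (4R,5R)-5-(hydroxymethyl)-2,2-dimethyl-1,3-dioxolane-4-carboxylate
Product: 13 (4S,5R)-5-(methoxycarbonyl)-2,2-dimethyl-1,3-dioxolane-4-carboxylic acid
Conditions: TEMPO (20 mol %), PhI(OAc)2 (2.2 equiv), MeCN/H2O, rt
Reagents that add atoms: water, O
Why: Oxoammonium oxidation of the primary alcohol to the acid; the ester-bearing carbon (future C8, R) keeps the pool configuration.

Step 8
Reactants: 9 methyl (2Z,4S,6E)-2-iodo-8,8-dimethoxy-4-[(triisopropylsilyl)oxy]-6-{[(triisopropylsilyl)oxy]methyl}octa-2,6-dienoate; 13 (4S,5R)-5-(methoxycarbonyl)-2,2-dimethyl-1,3-dioxolane-4-carboxylic acid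
Product: 14 methyl (4R,5S)-5-[(2E,4S,6E)-1,8,8-trimethoxy-1-oxo-4-[(triisopropylsilyl)oxy]-6-{[(triisopropylsilyl)oxy]methyl}octa-2,6-dien-2-yl]-2,2-dimethyl-1,3-dioxolane-4-carboxylate
Conditions: 13 (1.5 equiv), Ir[dF(CF3)ppy]2(dtbbpy)PF6 (1 mol %), NiCl2·glyme (10 mol %), 4,4′-di-tert-butyl-2,2′-bipyridine (15 mol %), Cs2CO3, DMSO, blue LEDs, rt
Reagents that add atoms: none
Why: Nickel/photoredox decarboxylative alkenylation of an α-oxy acid: the dioxolanyl radical is captured by the alkenylnickel species anti to the neighbouring ester, giving the trans-dioxolane (C9 = S), with retention of olefin geometry (C2 and C9 cis on C1=C10).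

Step 9
Reactants: 14 (dioxolane diester acetal, named in step 8)
Product: 15 methyl (4R,5S)-5-[(2E,4S,6E)-1-methoxy-1,8-dioxo-4-[(triisopropylsilyl)oxy]-6-{[(triisopropylsilyl)oxy]methyl}octa-2,6-dien-2-yl]-2,2-dimethyl-1,3-dioxolane-4-carboxylate
Conditions: oxalic acid, wet SiO2, CH2Cl2, rt
Reagents that add atoms: water, O
Why: The allylic dimethyl acetal hydrolyses far faster than the dioxolane ketal or the TIPS ethers, releasing the C6 enal.

Step 10
Reactants: 15 (enal, named in step 9)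
Product: 16 methyl (4R,5S)-5-[(2E,4S,6E,8S)-8-hydroxy-1-methoxy-1-oxo-4-[(triisopropylsilyl)oxy]-6-{[(triisopropylsilyl)oxy]methyl}deca-2,6,9-trien-2-yl]-2,2-dimethyl-1,3-dioxolane-4-carboxylate
Conditions: (CH2=CH)2Zn (from CH2=CHMgBr and ZnCl2), N,N,N′,N′-tetraethylethylenediamine, (−)-MIB [(2S)-3-exo-morpholinoisoborneol] (10 mol %), toluene, −20 °C
Reagents that add atoms: divinylzinc, C=C[Zn]C=C
Why: Amino-alcohol-catalysed enantioselective 1,2-addition of the vinylzinc reagent to the Si face of the enal sets C6 (S at this stage, which becomes 6R in the lactone); the esters are inert to the organozinc.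

Step 11
Reactants: 17 2-(bromomethyl)prop-2-enoic acid
Product: 18 2-[(phenylsulfonyl)methyl]prop-2-enoic acid
Conditions: PhSO2Na, MeOH, reflux
Reagents that add atoms: sodium benzenesulfinate, [Na+].[O-]S(=O)c1ccccc1
Why: Sulfinate displaces the allylic bromide (S-alkylation) to give the sulfonyl acrylic acid that will serve as the radical-leaving-group carrier.

Step 12
Reactants: 16 (vinyl carbinol, named in step 10); 18 2-[(phenylsulfonyl)methyl]prop-2-enoic acid
Product: 20 the (8S) 8-O-{2-[(phenylsulfonyl)methyl]prop-2-enoyl} ester of 16, via acid chloride 19 (not isolated)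
Conditions: 18, (COCl)2, cat. DMF, CH2Cl2, 0 °C; evaporate; then 16, 2,6-lutidine, CH2Cl2, −20 °C
Reagents that add atoms: none
Why: Acylation through the acid chloride with a hindered, non-nucleophilic base avoids SN2′ attack on the sulfonylmethyl acrylate; the C6–O bond is not touched.

Step 13
Reactants: 20 (diene ester, named in step 12)
Product: 21 methyl (4R,5S)-5-[(2E,4S,6E)-1-methoxy-1-oxo-7-{(2R)-5-oxo-4-[(phenylsulfonyl)methyl]-2,5-dihydrofuran-2-yl}-4-[(triisopropylsilyl)oxy]-6-{[(triisopropylsilyl)oxy]methyl}hepta-2,6-dien-2-yl]-2,2-dimethyl-1,3-dioxolane-4-carboxylate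
Conditions: second-generation Hoveyda–Grubbs catalyst (10 mol %), toluene, 80 °C
Reagents that add atoms: none
Why: Ring-closing metathesis between the only monosubstituted olefin and the acrylate builds the butenolide (C7=C11) bearing the CH2SO2Ph group on C11; the trisubstituted olefins are spectators.

Step 14
Reactants: 21 (butenolide methyl ester, named in step 13)
Product: 22 (4R,5S)-5-[(2E,4S,6E)-1-methoxy-1-oxo-7-{(2R)-5-oxo-4-[(phenylsulfonyl)methyl]-2,5-dihydrofuran-2-yl}-4-[(triisopropylsilyl)oxy]-6-{[(triisopropylsilyl)oxy]methyl}hepta-2,6-dien-2-yl]-2,2-dimethyl-1,3-dioxolane-4-carboxylic acid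
Conditions: Me3SnOH, ClCH2CH2Cl, 70 °C; 0.1 M HCl wash
Reagents that add atoms: trimethyltin hydroxide, C[Sn](C)(C)O
Why: Mild tin hydroxide hydrolysis cleaves the unhindered α-alkoxy methyl ester in preference to the hindered conjugated C14 ester and the butenolide, and is not basic enough to epimerise C6.

Step 15
Reactants: 22 (seco acid, named in step 14)
Product: 23 ten-membered α-methylene-γ-lactone (2S,6R,7S,8S,9S; 1(10)E,4E, both cis in the ring): 8,9-acetonide, 2,15-bis-TIPS ether, C14 methyl ester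
Conditions: Ir[dF(CF3)ppy]2(dtbbpy)PF6 (2 mol %), K2HPO4 (1.2 equiv), degassed DMSO (2 mM), blue LEDs, rt
Reagents that add atoms: none
Why: Proposed new method: the photoexcited trivalent iridium complex oxidises the C8 carboxylate, loss of CO2 gives the nucleophilic 1,3-dioxolan-4-yl radical, which adds 10-exo-trig to the electrophilic β-carbon C7 of the butenolide, and the resulting α-acyl radical expels PhSO2• (reduced to sulfinate by the divalent iridium species, closing the cycle) to unveil the exocyclic methylene; both new centres follow one rule, the forming ring bond goes anti to the neighbouring ring bond across each five-membered ring (anti to C10 on the dioxolane gives 8S, anti to C5 on the butenolide gives 7S and the trans-fused lactone), and the two cis ring olefins plus the two five-membered rings pre-organise the chain; the closest known reaction types are the intermolecular photoredox decarboxylative allylation of α-oxy acids with 2-(sulfonylmethyl)acrylates and the decarboxylative Giese macrocyclisation of peptides.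

Step 16
Reactants: 23 (macrocyclic acetonide, described in step 15)
Product: 24 the 8,9-diol of 23 (2,15-bis-TIPS ether, C14 methyl ester; 2S,6R,7R,8S,9S)
Conditions: CF3CO2H/H2O (9:1), CH2Cl2, 0 °C
Reagents that add atoms: none
Why: Acid hydrolysis of the isopropylidene ketal; TIPS ethers, the methyl ester and the lactone survive brief cold aqueous acid.

Step 17
Reactants: 24 (8,9-diol, described in step 16)
Product: 25 the 9-O-acetate of 24 (8-OH free)
Conditions: Ac2O (1.1 equiv), pyridine, CH2Cl2, −20 °C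
Reagents that add atoms: acetic anhydride, CC(=O)OC(C)=O
Why: Selective acylation of the allylic C9–OH, which is the more acidic hydroxyl and is flanked by a planar sp2 carbon, whereas C8–OH lies between two sp3 methines including the ring-fusion carbon.

Step 18
Reactants: 25 (9-acetate 8-alcohol, described in step 17)
Product: 26 the 8-O-angelate 9-O-acetate (2,15-bis-TIPS ether of the target)
Conditions: angelic acid, 2,4,6-trichlorobenzoyl chloride, Et3N, toluene, rt; then 25, 60 °C (no DMAP)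
Reagents that add atoms: angelic acid, C/C=C(/C)C(=O)O
Why: Yamaguchi esterification through the mixed anhydride acylates the hindered C8–OH; omitting DMAP avoids Z→E isomerisation to the tiglate.

Step 19
Reactants: 26 (bis-TIPS ether, described in step 18)
Product: 27 CNP0195669.2 (target)
Conditions: HF·pyridine, pyridine/THF, 0 °C → rt
Reagents that add atoms: none
Why: Buffered fluoride desilylation frees the C2 and C15 alcohols without acyl migration or addition to the α-methylene lactone.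

**Compound list**
1 | (S)-5-(hydroxymethyl)dihydrofuran-2(3H)-one | O=C1CC[C@@H](CO)O1 | starting material
2 | (S)-5-{[(triethylsilyl)oxy]methyl}dihydrofuran-2(3H)-one | CC[Si](CC)(CC)OC[C@@H]1CCC(=O)O1 | intermediate
3 | 2,2-dimethoxyacetaldehyde | COC(OC)C=O | starting material
4 | diethyl [(5S)-2-oxo-5-{[(triethylsilyl)oxy]methyl}oxolan-3-yl]phosphonate (lithium enolate in the flask) | CCOP(=O)(OCC)C1C[C@@H](CO[Si](CC)(CC)CC)OC1=O | intermediate
5 | (5S,3E)-3-(2,2-dimethoxyethylidene)-5-{[(triethylsilyl)oxy]methyl}dihydrofuran-2(3H)-one | COC(OC)/C=C1\C[C@@H](CO[Si](CC)(CC)CC)OC1=O | intermediate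
6 | (2E,4S)-2-(2,2-dimethoxyethylidene)-5-[(triethylsilyl)oxy]pentane-1,4-diol | COC(OC)/C=C(/CO)C[C@H](O)CO[Si](CC)(CC)CC | intermediate
7 | (2S,4E)-6,6-dimethoxy-1-[(triethylsilyl)oxy]-2-[(triisopropylsilyl)oxy]-4-{[(triisopropylsilyl)oxy]methyl}hex-4-ene | COC(OC)/C=C(/CO[Si](C(C)C)(C(C)C)C(C)C)C[C@H](O[Si](C(C)C)(C(C)C)C(C)C)CO[Si](CC)(CC)CC | intermediate
8 | (2S,4E)-6,6-dimethoxy-2-[(triisopropylsilyl)oxy]-4-{[(triisopropylsilyl)oxy]methyl}hex-4-enal | COC(OC)/C=C(/CO[Si](C(C)C)(C(C)C)C(C)C)C[C@H](O[Si](C(C)C)(C(C)C)C(C)C)C=O | intermediate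
9 | methyl (2Z,4S,6E)-2-iodo-8,8-dimethoxy-4-[(triisopropylsilyl)oxy]-6-{[(triisopropylsilyl)oxy]methyl}octa-2,6-dienoate | COC(OC)/C=C(/CO[Si](C(C)C)(C(C)C)C(C)C)C[C@H](O[Si](C(C)C)(C(C)C)C(C)C)/C=C(\I)C(=O)OC | intermediate
10 | 2,3-O-isopropylidene-D-erythronolactone | O=C1OC[C@H]2OC(C)(C)O[C@@H]12 | starting material
11 | potassium (4R,5R)-5-(hydroxymethyl)-2,2-dimethyl-1,3-dioxolane-4-carboxylate | [K+].[O-]C(=O)[C@@H]1OC(C)(C)O[C@@H]1CO | intermediate
12 | methyl (4R,5R)-5-(hydroxymethyl)-2,2-dimethyl-1,3-dioxolane-4-carboxylate | COC(=O)[C@@H]1OC(C)(C)O[C@@H]1CO | intermediate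
13 | (4S,5R)-5-(methoxycarbonyl)-2,2-dimethyl-1,3-dioxolane-4-carboxylic acid | COC(=O)[C@@H]1OC(C)(C)O[C@@H]1C(=O)O | intermediate
14 | methyl (4R,5S)-5-[(2E,4S,6E)-1,8,8-trimethoxy-1-oxo-4-[(triisopropylsilyl)oxy]-6-{[(triisopropylsilyl)oxy]methyl}octa-2,6-dien-2-yl]-2,2-dimethyl-1,3-dioxolane-4-carboxylate | COC(OC)/C=C(/CO[Si](C(C)C)(C(C)C)C(C)C)C[C@H](O[Si](C(C)C)(C(C)C)C(C)C)/C=C(/C(=O)OC)[C@@H]1OC(C)(C)O[C@H]1C(=O)OC | intermediate
15 | methyl (4R,5S)-5-[(2E,4S,6E)-1-methoxy-1,8-dioxo-4-[(triisopropylsilyl)oxy]-6-{[(triisopropylsilyl)oxy]methyl}octa-2,6-dien-2-yl]-2,2-dimethyl-1,3-dioxolane-4-carboxylate | O=C/C=C(/CO[Si](C(C)C)(C(C)C)C(C)C)C[C@H](O[Si](C(C)C)(C(C)C)C(C)C)/C=C(/C(=O)OC)[C@@H]1OC(C)(C)O[C@H]1C(=O)OC | intermediate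
16 | methyl (4R,5S)-5-[(2E,4S,6E,8S)-8-hydroxy-1-methoxy-1-oxo-4-[(triisopropylsilyl)oxy]-6-{[(triisopropylsilyl)oxy]methyl}deca-2,6,9-trien-2-yl]-2,2-dimethyl-1,3-dioxolane-4-carboxylate | C=C[C@H](O)/C=C(/CO[Si](C(C)C)(C(C)C)C(C)C)C[C@H](O[Si](C(C)C)(C(C)C)C(C)C)/C=C(/C(=O)OC)[C@@H]1OC(C)(C)O[C@H]1C(=O)OC | intermediate
17 | 2-(bromomethyl)prop-2-enoic acid | C=C(CBr)C(=O)O | starting material
18 | 2-[(phenylsulfonyl)methyl]prop-2-enoic acid | C=C(CS(=O)(=O)c1ccccc1)C(=O)O | intermediate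
19 | 2-[(phenylsulfonyl)methyl]prop-2-enoyl chloride | C=C(CS(=O)(=O)c1ccccc1)C(Cl)=O | intermediate
20 | (8S) 8-O-{2-[(phenylsulfonyl)methyl]prop-2-enoyl} ester of 16 | C=C[C@H](OC(=O)C(=C)CS(=O)(=O)c1ccccc1)/C=C(/CO[Si](C(C)C)(C(C)C)C(C)C)C[C@H](O[Si](C(C)C)(C(C)C)C(C)C)/C=C(/C(=O)OC)[C@@H]2OC(C)(C)O[C@H]2C(=O)OC | intermediate
21 | methyl (4R,5S)-5-[(2E,4S,6E)-1-methoxy-1-oxo-7-{(2R)-5-oxo-4-[(phenylsulfonyl)methyl]-2,5-dihydrofuran-2-yl}-4-[(triisopropylsilyl)oxy]-6-{[(triisopropylsilyl)oxy]methyl}hepta-2,6-dien-2-yl]-2,2-dimethyl-1,3-dioxolane-4-carboxylate | O=C1O[C@@H](C=C1CS(=O)(=O)c2ccccc2)/C=C(/CO[Si](C(C)C)(C(C)C)C(C)C)C[C@H](O[Si](C(C)C)(C(C)C)C(C)C)/C=C(/C(=O)OC)[C@@H]3OC(C)(C)O[C@H]3C(=O)OC | intermediate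
22 | (4R,5S)-dioxolane-4-carboxylic acid corresponding to 21 | O=C1O[C@@H](C=C1CS(=O)(=O)c2ccccc2)/C=C(/CO[Si](C(C)C)(C(C)C)C(C)C)C[C@H](O[Si](C(C)C)(C(C)C)C(C)C)/C=C(/C(=O)OC)[C@@H]3OC(C)(C)O[C@H]3C(=O)O | intermediate
23 | macrocyclic α-methylene lactone, 8,9-acetonide, 2,15-bis-TIPS ether, C14 methyl ester (2S,6R,7S,8S,9S) | C=C1C(=O)O[C@@H]2/C=C(/CO[Si](C(C)C)(C(C)C)C(C)C)C[C@H](O[Si](C(C)C)(C(C)C)C(C)C)/C=C(/C(=O)OC)[C@@H]3OC(C)(C)O[C@H]3[C@@H]12 | intermediate
24 | 8,9-diol, 2,15-bis-TIPS ether (2S,6R,7R,8S,9S) | C=C1C(=O)O[C@@H]2/C=C(/CO[Si](C(C)C)(C(C)C)C(C)C)C[C@H](O[Si](C(C)C)(C(C)C)C(C)C)/C=C(/C(=O)OC)[C@H](O)[C@@H](O)[C@@H]12 | intermediate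
25 | 9-O-acetate 8-alcohol, 2,15-bis-TIPS ether | C=C1C(=O)O[C@@H]2/C=C(/CO[Si](C(C)C)(C(C)C)C(C)C)C[C@H](O[Si](C(C)C)(C(C)C)C(C)C)/C=C(/C(=O)OC)[C@H](OC(C)=O)[C@@H](O)[C@@H]12 | intermediate
26 | 8-O-angelate 9-O-acetate, 2,15-bis-TIPS ether | C=C1C(=O)O[C@@H]2/C=C(/CO[Si](C(C)C)(C(C)C)C(C)C)C[C@H](O[Si](C(C)C)(C(C)C)C(C)C)/C=C(/C(=O)OC)[C@H](OC(C)=O)[C@@H](OC(=O)/C(C)=C\C)[C@@H]12 | intermediate
27 | CNP0195669.2 | C=C1C(=O)O[C@@H]2/C=C(/CO)C[C@H](O)/C=C(/C(=O)OC)[C@H](OC(C)=O)[C@@H](OC(=O)/C(C)=C\C)[C@@H]12 | target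

**Step count**
Total: 19 steps. Longest linear sequence: 16 steps (steps 1–5, 8–10, 12–19); steps 6–7 and 11 are side branches.

**Three steps most likely to fail**

Step 15 (radical macrocyclisation). The ten-membered closure must outrun 1,5-hydrogen transfer from the allylic, silyloxy-bearing C2–H to the C8 radical across the cis C1=C10 olefin; that transfer is disfavoured by allylic strain but not excluded. Oligomerisation, base-induced epimerisation at C6 and the wrong face at C7 are further risks.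

Step 17 (selective 9-O-acetylation, with possible acetyl migration during step 18).

Step 8 (decarboxylative alkenylation of a hindered α-iodoenoate; trans selectivity and olefin integrity). The fallback sets out from 13 (with 9) and rejoins at 14, replacing oxidative photoredox activation by a thermal reductive cross-electrophile coupling. Acid 13 is converted with N-hydroxyphthalimide and diisopropylcarbodiimide into the redox-active ester F1, which is coupled with 9 using NiBr2·glyme, 4,4′-di-tert-butyl-2,2′-bipyridine and Zn powder in dimethylacetamide to give 14.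

**Further compounds**
F1 | step 8 | 4-(1,3-dioxoisoindolin-2-yl) 5-methyl (4S,5R)-2,2-dimethyl-1,3-dioxolane-4,5-dicarboxylate | COC(=O)[C@@H]1OC(C)(C)O[C@@H]1C(=O)ON3C(=O)c2ccccc2C3=O
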